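Slowness comes first here: at the start none of the gas phase is in solution, so a target route that needs dissolved gas starts weak. If two routes compete for one substrate, each removing it at its own first-order rate constant, what each makes in a time window stands in the ratio of those constants. If the target route needs dissolved gas, its constant is pseudo-first-order, a true constant times [dissolved gas], and the ratio follows the gas.

| flask | substrate | gas phase | protic impurity | remark | time |
|---|---|---|---|---|---|
| winter | 0.50 M | 200 mM (held) | 0.035 M | run made earlier |  |
| noon | 0.50 M | 200 mM (held) | 0.055 M | run made earlier |  |
| flask | 0.50 M | 200 mM (held) | 0.0250 M |  | 2.0 min |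

| run | time / s | target / % | substrate / % |
|---|---|---|---|
| winter | 20.0 | 23 | 28 |
| winter | 40.0 | 35 | 6 |
| winter | 60.0 | 35 | 2 |
| winter | 80.0 | 37 | 0 |
| winter | 90.0 | 33 | 1 |
| winter | 120 | 39 | 0 |
| noon | 10.0 | 13 | 59 |
| noon | 15.0 | 18 | 42 |
| noon | 25.0 | 26 | 18 |
| noon | 40.0 | 34 | 7 |
| noon | 80.0 | 36 | 3 |
| noon | 120 | 36 | 1 |

(readings scatter by 1.5 percentage points)

- the numbers in the tables scatter with a standard deviation of 1.5 percentage points
- at the start none of the gas phase is in solution

- Tuesday's: doubling the transfer coefficient of the gas phase, all else as stated
- Saturday's: doubling the saturation concentration of gas phase, all else as stated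

- target at 2.0 min, in percent of the substrate charged
- concentration of dissolved gas in solution at 30 s, in percent of saturation
- the change that raises the amount of target at 2.0 min, in percent of the substrate charged most ("none" if none brings more than 2 percentage points) (Tuesday's / Saturday's / none)
- amount of target at 2.0 min, in percent of the substrate charged, after Saturday's

Noon's last reading gives 0.571 for the odds, target made per substrate lost to the other route, the usual selectivity factor. Up to 25.0 s the noon run reads odds of 0.464, and after it 1.43, a rough reading given the scatter of 1.5 percentage points. In the noon run the odds read higher late than early, so I read the other route as independent of the gas.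

The last target readings, 39% at 0.035 M impurity and 36% at 0.055 M, differ by 3 points, so I carry the same odds to the flask at 0.0250 M. The winter run reads 0% substrate at 120 s, so I take the flask's substrate as consumed by 2.0 min, and my reckoning gives odds/(1 + odds), or 36.3% target. Saturday's doubles the gas ceiling, so, taking the target route as proportional to [dissolved gas], I double the odds and get 53.3%. Tuesday's brings the gas sooner to the same ceiling, so I choose Saturday's. Odds give a ratio rather than a level, so I set no figure of my own for the gas at 30 s.

The forecast says 37%, 68%, none and 38%, holding that “selectivity is largely gas-independent”. It differs from my reckoning on the best change and on the yield after Saturday's.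

The flask gives 36.9% target, gas at 76.9% of saturation at 30 s, and 51.5% after Saturday's, which gains 15 points against 6.7 points for Tuesday's. gas phase ⇌ dissolved gas, rate k1*(csat - [dissolved gas]) (kL = 0.210 s⁻¹); substrate → side product (k = 0.0410 s⁻¹); dissolved gas + protic impurity → quenched reagent (k = 3.50 M⁻¹ s⁻¹); substrate + dissolved gas → target (k = 0.250 M⁻¹ s⁻¹); dissolved gas ⇌ dormant form (K = 1.90, k = 0.280 s⁻¹)

By 30 s, in this flask read early, the side step has made 56.7% and the target step 30.2%, odds of 0.533, with dissolved gas at 0.154 M and 13.1% of the substrate still there. That remaining substrate then splits at odds of 1.04 while the gas rises to 0.200 M, leaving this flask at whole-run odds of 0.585.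

The runs stem from a simulated flask for substances that don't exist; the scatter is artificial.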